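**Retrosynthetic overview**
1. The last skeletal event is a tethered vinylketene/ynol ether benzannulation of an (S)-α-diazo enone ethynyl ether. A Wolff shift makes C4a–C5, an intramolecular [2+2] makes C7–C8 and C4a–C8a (ring C), and 4π opening followed by 6π closure makes C6–C7 (ring A). Fluoride then frees the C5' phenol.
2. Feature used: ring A is a resorcinol monoether with O1 on C8a, H on C8, a free OH on C7 and the quaternary 1,1-dimethylallyl carbon on C6. C4a is tied to O1 through C4–C3–C2. This is the substitution pattern of a vinylketene plus alkoxyalkyne annulation in which the two partners are already linked.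
3. The diazo enone comes from diazo transfer on the enone. The enone comes from a C2–C3–C4–C4a–C7 aldehyde and an (E)-alkenyllithium (C5, C6 and the quaternary carbon, from 2,2-dimethylbut-3-enoic acid). C8a and C8 come from trichloroethylene through a 1,2-dichlorovinyl ether.
4. The aldehyde comes from the bromo chromene aldehyde by Brown allylation (sets C2), ortho-prenylation, O-dichlorovinylation and hydroformylation. The bromo chromene aldehyde comes from a propargyl Claisen cascade on 6-bromoprotocatechualdehyde, where the bromine marks C2'.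
5. Ring order: B (bought), D (step 4), then C and A together (step 15).

Key step: step 15

Abbreviation used in names: Ar = 2,2-dimethyl-5-(3-methylbut-2-en-1-yl)-8-(triisopropylsilyloxy)-2H-chromen-6-yl, the complete B/D unit. Flavan numbering is used for atoms.

Assumption: the allylic carbinol carbon made in step 12 forms as a mixture of epimers. It is drawn without configuration because step 13 erases it.

Remark: the C5' phenol is carried as a TIPS ether, because a smaller aryl silyl ether would be at risk from KH, alkyllithiums and LiHMDS. All ethynyl ethers are kept at or below 25 °C, away from acid, and chromatographed on amine-washed silica.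

**Step 1**
Reactants: 1 2-bromo-4,5-dimethoxybenzaldehyde
Product: 2 2-bromo-4,5-dihydroxybenzaldehyde
Conditions: BBr3 (2.5 equiv), CH2Cl2, −78 °C to rt; H2O
Reagents that add atoms: none
Why: Lewis acid cleavage of both aryl methyl ethers (BBr3 demethylation) leaves the aldehyde and the aryl bromide untouched, and gives a catechol that already carries a halogen at the future C2'.

**Step 2**
Reactants: 2 2-bromo-4,5-dihydroxybenzaldehyde; 3 3-chloro-3-methylbut-1-yne
Product: 4 2-bromo-5-hydroxy-4-[(2-methylbut-3-yn-2-yl)oxy]benzaldehyde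
Conditions: DBU (1.05 equiv), CuCl2·2H2O (1 mol %), MeCN, 0 °C, argon
Reagents that add atoms: none
Why: In this copper-catalysed O-propargylation of a phenoxide with a tertiary propargylic chloride, one equivalent of base ionises only the C4 hydroxyl, which is para to the formyl group and clearly the more acidic, so the ether should form there.

**Step 3**
Reactants: 4 2-bromo-5-hydroxy-4-[(2-methylbut-3-yn-2-yl)oxy]benzaldehyde
Product: 5 2-bromo-4-[(2-methylbut-3-yn-2-yl)oxy]-5-(triisopropylsilyloxy)benzaldehyde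
Conditions: TIPSCl, imidazole, DMF, rt
Reagents that add atoms: triisopropylsilyl chloride CC(C)[Si](Cl)(C(C)C)C(C)C
Why: Standard phenol silylation masks the remaining hydroxyl, so it cannot add to the alkyne during the thermal step and survives the strong bases used later.

**Step 4**
Reactants: 5 2-bromo-4-[(2-methylbut-3-yn-2-yl)oxy]-5-(triisopropylsilyloxy)benzaldehyde
Product: 7 5-bromo-2,2-dimethyl-8-(triisopropylsilyloxy)-2H-chromene-6-carbaldehyde, via ortho-allenylphenol 6 (not isolated)
Conditions: 1,2-dichlorobenzene, 180 °C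
Reagents that add atoms: none
Why: The aromatic propargyl Claisen rearrangement, rearomatisation, 1,5-H shift and oxa-6π closure build ring D, and only the ortho carbon between the ether oxygen and the bromine is free, so one regioisomer is possible.

**Step 5**
Reactants: 7 5-bromo-2,2-dimethyl-8-(triisopropylsilyloxy)-2H-chromene-6-carbaldehyde
Product: 9 (S)-1-[5-bromo-2,2-dimethyl-8-(triisopropylsilyloxy)-2H-chromen-6-yl]but-3-en-1-ol, via borinate ester 8 (not isolated)
Conditions: (−)-Ipc2B(allyl) (the reagent derived from (+)-α-pinene, 1.3 equiv), Et2O, −78 °C; NaBO3·4H2O, THF/H2O, rt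
Reagents that add atoms: (−)-B-allyldiisopinocampheylborane C=CCB([C@@H]1C[C@@H]2C[C@H]([C@H]1C)C2(C)C)[C@@H]1C[C@@H]2C[C@H]([C@H]1C)C2(C)C
Why: In the Brown asymmetric allylboration the chair transition state of the (+)-α-pinene-derived reagent delivers allyl to the Si face of aryl aldehydes, which sets the future C2 as S and brings in C3, C4 and C4a.

**Step 6**
Reactants: 9 (S)-1-[5-bromo-2,2-dimethyl-8-(triisopropylsilyloxy)-2H-chromen-6-yl]but-3-en-1-ol; 10 1-bromo-3-methylbut-2-ene (prenyl bromide)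
Product: 12 (S)-1-Ar-but-3-en-1-ol, via dilithio species 11 (not isolated)
Conditions: n-BuLi (2.2 equiv), THF, −78 °C; CuBr·SMe2 (1.1 equiv), −78 to −40 °C; 10 (1.3 equiv), −78 to 0 °C; H2O
Reagents that add atoms: none
Why: Bromine–lithium exchange on the lithium alkoxide, transmetalation to copper and SN2 allylic substitution on prenyl bromide place the linear prenyl group exactly where the bromine stood, and the carbinol carbon takes no part.

**Step 7**
Reactants: 12 (S)-1-Ar-but-3-en-1-ol; 13 trichloroethylene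
Product: 15 (S)-1-Ar-but-3-en-1-yl (E)-1,2-dichlorovinyl ether, via dichloroacetylene 14 (not isolated)
Conditions: KH (1.5 equiv), THF, 0 °C; 13 (1.1 equiv), −50 °C to rt
Reagents that add atoms: none
Why: The potassium alkoxide adds in an anti sense to dichloroacetylene formed in situ (the trichloroethylene route to dichlorovinyl ethers, proven on hindered secondary benzylic alcohols), and only the O–H bond is broken, so C2 keeps its configuration.

**Step 8**
Reactants: 15 (S)-1-Ar-but-3-en-1-yl (E)-1,2-dichlorovinyl ether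
Product: 16 (S)-5-Ar-5-[(E)-1,2-dichlorovinyloxy]pentanal
Conditions: Rh(acac)(CO)2 (1 mol %), BIPHEPHOS (2 mol %), CO/H2 (1:1, 5 bar), THF, 60 °C
Reagents that add atoms: carbon monoxide [C-]#[O+]
Why: Linear-selective rhodium/bisphosphite hydroformylation reacts only at the monosubstituted alkene, since the prenyl, chromene and dichlorovinyl C=C bonds are much slower, and it adds the one missing carbon, the future C7.

**Step 9**
Reactants: 17 2,2-dimethylbut-3-enoic acid
Product: 18 2,2-dimethylbut-3-en-1-ol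
Conditions: LiAlH4, Et2O, 0 °C to rt; Fieser work-up
Reagents that add atoms: none
Why: Hydride reduction of a carboxylic acid does not touch the isolated vinyl group.

**Step 10**
Reactants: 18 2,2-dimethylbut-3-en-1-ol
Product: 19 2,2-dimethylbut-3-enal
Conditions: Dess–Martin periodinane, CH2Cl2, 0 °C to rt; filtered and used as a solution
Reagents that add atoms: none
Why: The Dess–Martin oxidation gives a non-enolisable, volatile aldehyde that cannot isomerise and is carried on without concentration.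

**Step 11**
Reactants: 19 2,2-dimethylbut-3-enal
Product: 20 (E)-1-iodo-3,3-dimethylpenta-1,4-diene
Conditions: CrCl2 (6 equiv), CHI3 (2 equiv), THF, 0 °C
Reagents that add atoms: iodoform IC(I)I
Why: The Takai olefination is strongly E-selective with α-branched aldehydes and installs the future C5 as an iodoalkene carbon.

**Step 12**
Reactants: 16 (S)-5-Ar-5-[(E)-1,2-dichlorovinyloxy]pentanal; 20 (E)-1-iodo-3,3-dimethylpenta-1,4-diene
Product: 23 (4E,10S)-10-Ar-10-(ethynyloxy)-3,3-dimethyldeca-1,4-dien-6-ol, via alkenyllithium 21 (not isolated), via lithium alkoxide 22 (not isolated)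
Conditions: 20 (1.3 equiv), t-BuLi (2.6 equiv), Et2O, −78 °C; 16, THF, −78 °C; n-BuLi (3 equiv), −78 to −40 °C; H2O, −78 to 0 °C
Reagents that add atoms: none
Why: Iodine–lithium exchange with retention of alkene geometry and 1,2-addition to the aldehyde give an alkoxide that is inert to n-BuLi, so the second stage of the trichloroethylene ynol ether synthesis (dehydrochlorination, chlorine–lithium exchange, protonation) can follow in the same flask.

**Step 13**
Reactants: 23 (4E,10S)-10-Ar-10-(ethynyloxy)-3,3-dimethyldeca-1,4-dien-6-ol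
Product: 24 (4E,10S)-10-Ar-10-(ethynyloxy)-3,3-dimethyldeca-1,4-dien-6-one
Conditions: activated MnO2 (excess), CH2Cl2, 0 °C to rt
Reagents that add atoms: none
Why: Heterogeneous MnO2 allylic oxidation is neutral and releases no acid, so the acid-sensitive ethynyl ether should survive while both carbinol epimers converge on one enone.

**Step 14**
Reactants: 24 (4E,10S)-10-Ar-10-(ethynyloxy)-3,3-dimethyldeca-1,4-dien-6-one
Product: 26 (4E,10S)-10-Ar-7-diazo-10-(ethynyloxy)-3,3-dimethyldeca-1,4-dien-6-one, via trifluoroacetyl diketone 25 (not isolated)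
Conditions: LiHMDS (1.1 equiv), THF, −78 °C; CF3CO2CH2CF3 (1.2 equiv), −78 °C; pH 7 buffer; MsN3 (1.5 equiv), Et3N (1.5 equiv), H2O (1 equiv), MeCN, 20 °C; used at once
Reagents that add atoms: methanesulfonyl azide CS(=O)(=O)N=[N+]=[N-]; 2,2,2-trifluoroethyl trifluoroacetate O=C(OCC(F)(F)F)C(F)(F)F (its CF3CO group stays only in 25)
Why: In this detrifluoroacetylative (Regitz-type) diazo transfer the γ-carbon is quaternary, so only the α'-CH2 (future C4a) can be enolised, the ketone is more acidic than the acetylenic C–H, and a neutral quench replaces the usual acid wash to spare the ynol ether.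

**Step 15**
Reactants: 26 (4E,10S)-10-Ar-7-diazo-10-(ethynyloxy)-3,3-dimethyldeca-1,4-dien-6-one
Product: 31 (2S)-2-Ar-6-(2-methylbut-3-en-2-yl)chroman-7-ol (5'-O-TIPS kazinol H), via vinylketene 27 (not isolated), via bicyclic cyclobutenone 28 (not isolated), via dienylketene 29 (not isolated), via cyclohexadienone 30 (not isolated)
Conditions: hν (LED, 420–450 nm), degassed toluene (0.005 M), 15 °C until 26 is consumed; then 90 °C
Reagents that add atoms: none
Why: Proposed new method: light expels N2 from 26 and the alkenyl group moves from the carbonyl carbon to the diazo carbon (Wolff rearrangement, C4a–C5) to give vinylketene 27, whose electrophilic ketene carbon C7 is attacked by the nucleophilic terminal alkyne carbon C8 while C4a bonds to the oxygen-bearing C8a, a formal [2+2] giving 28; on heating 28 opens (4π) to dienylketene 29, which closes (6π, C6–C7) to 30 and tautomerises to the C7 phenol. The closest known reaction types are the intermolecular Danheiser benzannulation of photochemically generated vinylketenes with alkoxy- and siloxyalkynes, intramolecular ketene [2+2] cycloadditions, and the visible-light Wolff rearrangement of diazo ketones bearing an alkyl group on the diazo carbon; the tether between the two partners is the new element. Ring C closes in the cycloaddition as a 6-exo-dig attack of C4a on C8a (the six-membered half of a 2-oxabicyclo[4.2.0]octenone), and ring A closes by disrotatory 6π electrocyclisation of 29, in which the endocyclic C4a=C8a bond of the dihydropyran holds the ketene and alkenyl arms cis, so no unproductive dienylketene geometry exists. No lasting stereocentre is created, since the quaternary C4a of 28 and the sp3 C6 of 30 vanish on ring opening and aromatisation, and C2 lies outside the reacting π system under neutral conditions and keeps its S configuration. The step needs head-to-tail regiochemistry (C7 to C8, C4a to C8a), which the ynol ether polarity and the four-atom chain C4–C3–C2–O1 both impose, chemoselectivity for the ynol ether over the prenyl, chromene and vinyl C=C bonds, which its much higher nucleophilicity and proximity secure, and the 1,1-dimethylallyl group on C6, which is fixed because the quaternary carbon already sits on the enone terminus. High dilution suppresses ketene dimerisation, light of 420–450 nm is not absorbed by the 2H-chromene (no photochromic ring opening), and heating begins only after the thermally fragile benzylic ynol ether has been consumed at 15 °C.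

**Step 16**
Reactants: 31 (2S)-2-Ar-6-(2-methylbut-3-en-2-yl)chroman-7-ol
Product: 32 kazinol H
Conditions: TBAF, AcOH (1:1), THF, 0 °C
Reagents that add atoms: none
Why: Buffered fluoride desilylation of the single aryl silyl ether is non-acidic, so the para-alkoxybenzylic C2–O1 bond, the chromene and both prenyl-type groups are left alone.

**Compound list**
1 | 2-bromo-4,5-dimethoxybenzaldehyde | COc1cc(Br)c(C=O)cc1OC | starting material
2 | 2-bromo-4,5-dihydroxybenzaldehyde | O=Cc1cc(O)c(O)cc1Br | intermediate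
3 | 3-chloro-3-methylbut-1-yne | C#CC(C)(C)Cl | starting material
4 | 2-bromo-5-hydroxy-4-[(2-methylbut-3-yn-2-yl)oxy]benzaldehyde | O=Cc1cc(O)c(OC(C)(C)C#C)cc1Br | intermediate
5 | 2-bromo-4-[(2-methylbut-3-yn-2-yl)oxy]-5-(triisopropylsilyloxy)benzaldehyde | O=Cc1cc(O[Si](C(C)C)(C(C)C)C(C)C)c(OC(C)(C)C#C)cc1Br | intermediate
6 | 2-bromo-4-hydroxy-3-(3-methylbuta-1,2-dienyl)-5-(triisopropylsilyloxy)benzaldehyde | O=Cc1cc(O[Si](C(C)C)(C(C)C)C(C)C)c(O)c(C=C=C(C)C)c1Br | intermediate
7 | 5-bromo-2,2-dimethyl-8-(triisopropylsilyloxy)-2H-chromene-6-carbaldehyde | O=Cc1cc(O[Si](C(C)C)(C(C)C)C(C)C)c2c(c1Br)C=CC(C)(C)O2 | intermediate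
8 | (S)-1-(bromochromenyl)but-3-enyl diisopinocampheylborinate | O([C@H](c1cc(O[Si](C(C)C)(C(C)C)C(C)C)c2c(c1Br)C=CC(C)(C)O2)CC=C)B([C@@H]1C[C@@H]2C[C@H]([C@H]1C)C2(C)C)[C@@H]1C[C@@H]2C[C@H]([C@H]1C)C2(C)C | intermediate
9 | (S)-1-[5-bromo-2,2-dimethyl-8-(triisopropylsilyloxy)-2H-chromen-6-yl]but-3-en-1-ol | O[C@H](c1cc(O[Si](C(C)C)(C(C)C)C(C)C)c2c(c1Br)C=CC(C)(C)O2)CC=C | intermediate
10 | 1-bromo-3-methylbut-2-ene | CC(C)=CCBr | starting material
11 | C5-lithio lithium alkoxide of 9 | [Li]O[C@H](c1cc(O[Si](C(C)C)(C(C)C)C(C)C)c2c(c1[Li])C=CC(C)(C)O2)CC=C | intermediate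
12 | (S)-1-Ar-but-3-en-1-ol | O[C@H](c1cc(O[Si](C(C)C)(C(C)C)C(C)C)c2c(c1CC=C(C)C)C=CC(C)(C)O2)CC=C | intermediate
13 | trichloroethylene | ClC=C(Cl)Cl | starting material
14 | dichloroacetylene | ClC#CCl | intermediate
15 | (S)-1-Ar-but-3-en-1-yl (E)-1,2-dichlorovinyl ether | Cl/C=C(/Cl)O[C@H](c1cc(O[Si](C(C)C)(C(C)C)C(C)C)c2c(c1CC=C(C)C)C=CC(C)(C)O2)CC=C | intermediate
16 | (S)-5-Ar-5-[(E)-1,2-dichlorovinyloxy]pentanal | Cl/C=C(/Cl)O[C@H](c1cc(O[Si](C(C)C)(C(C)C)C(C)C)c2c(c1CC=C(C)C)C=CC(C)(C)O2)CCCC=O | intermediate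
17 | 2,2-dimethylbut-3-enoic acid | C=CC(C)(C)C(=O)O | starting material
18 | 2,2-dimethylbut-3-en-1-ol | C=CC(C)(C)CO | intermediate
19 | 2,2-dimethylbut-3-enal | C=CC(C)(C)C=O | intermediate
20 | (E)-1-iodo-3,3-dimethylpenta-1,4-diene | C=CC(C)(C)/C=C/I | intermediate
21 | (E)-(3,3-dimethylpenta-1,4-dienyl)lithium | C=CC(C)(C)/C=C/[Li] | intermediate
22 | lithium (4E,10S)-10-Ar-10-[(E)-1,2-dichlorovinyloxy]-3,3-dimethyldeca-1,4-dien-6-olate | Cl/C=C(/Cl)O[C@H](c1cc(O[Si](C(C)C)(C(C)C)C(C)C)c2c(c1CC=C(C)C)C=CC(C)(C)O2)CCCC(O[Li])/C=C/C(C)(C)C=C | intermediate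
23 | (4E,10S)-10-Ar-10-(ethynyloxy)-3,3-dimethyldeca-1,4-dien-6-ol | C#CO[C@H](c1cc(O[Si](C(C)C)(C(C)C)C(C)C)c2c(c1CC=C(C)C)C=CC(C)(C)O2)CCCC(O)/C=C/C(C)(C)C=C | intermediate
24 | (4E,10S)-10-Ar-10-(ethynyloxy)-3,3-dimethyldeca-1,4-dien-6-one | C#CO[C@H](c1cc(O[Si](C(C)C)(C(C)C)C(C)C)c2c(c1CC=C(C)C)C=CC(C)(C)O2)CCCC(=O)/C=C/C(C)(C)C=C | intermediate
25 | (4E,10S)-10-Ar-10-(ethynyloxy)-3,3-dimethyl-7-(trifluoroacetyl)deca-1,4-dien-6-one | C#CO[C@H](c1cc(O[Si](C(C)C)(C(C)C)C(C)C)c2c(c1CC=C(C)C)C=CC(C)(C)O2)CCC(C(=O)C(F)(F)F)C(=O)/C=C/C(C)(C)C=C | intermediate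
26 | (4E,10S)-10-Ar-7-diazo-10-(ethynyloxy)-3,3-dimethyldeca-1,4-dien-6-one | C#CO[C@H](c1cc(O[Si](C(C)C)(C(C)C)C(C)C)c2c(c1CC=C(C)C)C=CC(C)(C)O2)CCC(=[N+]=[N-])C(=O)/C=C/C(C)(C)C=C | intermediate
27 | (3E)-2-[(3S)-3-Ar-3-(ethynyloxy)propyl]-5,5-dimethylhepta-1,3,6-trien-1-one | C#CO[C@H](c1cc(O[Si](C(C)C)(C(C)C)C(C)C)c2c(c1CC=C(C)C)C=CC(C)(C)O2)CCC(=C=O)/C=C/C(C)(C)C=C | intermediate
28 | (3S)-3-Ar-6-[(E)-3,3-dimethylpenta-1,4-dienyl]-2-oxabicyclo[4.2.0]oct-1(8)-en-7-one | O=C1C=C2O[C@H](c3cc(O[Si](C(C)C)(C(C)C)C(C)C)c4c(c3CC=C(C)C)C=CC(C)(C)O4)CCC12/C=C/C(C)(C)C=C | intermediate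
29 | 2-{(2S)-2-Ar-5-[(E)-3,3-dimethylpenta-1,4-dienyl]-3,4-dihydro-2H-pyran-6-yl}ethenone | O=C=CC1=C(/C=C/C(C)(C)C=C)CC[C@@H](c2cc(O[Si](C(C)C)(C(C)C)C(C)C)c3c(c2CC=C(C)C)C=CC(C)(C)O3)O1 | intermediate
30 | (2S)-2-Ar-6-(2-methylbut-3-en-2-yl)-3,4-dihydro-2H-chromen-7(6H)-one | O=C1C=C2O[C@H](c3cc(O[Si](C(C)C)(C(C)C)C(C)C)c4c(c3CC=C(C)C)C=CC(C)(C)O4)CCC2=CC1C(C)(C)C=C | intermediate
31 | (2S)-2-Ar-6-(2-methylbut-3-en-2-yl)chroman-7-ol (5'-O-TIPS kazinol H) | C=CC(C)(C)c1cc2c(cc1O)O[C@H](c1cc(O[Si](C(C)C)(C(C)C)C(C)C)c3c(c1CC=C(C)C)C=CC(C)(C)O3)CC2 | intermediate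
32 | kazinol H | C=CC(C)(C)c1cc2c(cc1O)O[C@H](c1cc(O)c3c(c1CC=C(C)C)C=CC(C)(C)O3)CC2 | target

**Total step count:** 16. **Longest linear sequence:** 13 (steps 1–8 and 12–16).

**Steps most likely to fail**

**Step 15.**
- Possible failures:
  - The carbene may undergo a 1,2-hydrogen shift from C4 instead of the Wolff shift.
  - The diazo group may add as a dipole to the tethered ynol ether before photolysis.
  - The cycloaddition across the four-atom tether may be too slow. The vinylketene would then dimerise or close to a monocyclic cyclobutenone, while the benzylic ynol ether decays by a sigmatropic shift onto C6' or by retro-ene loss of ketene.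
- Fallback (known chemistry only): the two ring closures are uncoupled.
  - From 7, allylboration with the enantiomeric (+)-Ipc2B(allyl) gives the (R)-bromo carbinol F1.
  - Prenylation as in step 6 gives the (R)-carbinol F2, and TBSOTf/2,6-lutidine gives the silyl ether F3.
  - Hydroformylation as in step 8 gives the aldehyde F4, addition of 21 gives the allylic alcohol F5, and MnO2 gives the enone F6.
  - Detrifluoroacetylative diazo transfer gives the diazo enone F7.
  - Irradiation of F7 with an excess of (triisopropylsilyloxy)ethyne, then heating, is the Danheiser benzannulation in its established intermolecular form. It gives the resorcinol monosilyl ether F8 with the same control of the C6 substituent.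
  - TBAF removes the three silyl groups to give the tetraol F9.
  - A Mitsunobu cyclisation (PPh3, DIAD, dilute THF) closes ring C by SN2 attack of the C8a phenol on C2 with inversion (R to S). The route is rejoined at 32.

**Step 14.**
- Possible failures:
  - Deprotonation and trifluoroacetylation may compete at the acetylenic C–H.
  - The ethynyl ether may hydrate during the two-stage work-up.
- Fallback: the acidic hydrogen is replaced by silicon, and the enone is made by a Weinreb ketone synthesis.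
  - From 16, Pinnick oxidation gives the acid F10, and CDI followed by MeNH(OMe)·HCl gives the Weinreb amide F11.
  - Addition of 21 gives the stable tetrahedral chelate. In the same flask n-BuLi turns the dichlorovinyl ether into the lithium acetylide, and Me3SiCl caps it.
  - Aqueous work-up releases the C-silylated ynol ether enone F12, which is also the more robust ynol ether.
  - Diazo transfer gives the diazo enone F13, and the conditions of step 15 give the 8-trimethylsilyl flavan F14.
  - TBAF in wet THF removes the O-TIPS group and should protodesilylate C8, which is flanked by O1 and the C7 phenoxide. The route is rejoined at 32.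

**Step 12.**
- Possible failures:
  - The alkenyllithium may attack the dichlorovinyl ether.
  - The aldehyde may be enolised.
  - The ethynyl ether may be lost on isolation from a strongly basic mixture.
- Fallback: the carbon–carbon bond is made without an organolithium, and the two events are separated.
  - From 16 and 20, a Nozaki–Hiyama–Kishi coupling (CrCl2, cat. NiCl2, DMF, rt) gives the neutral allylic alcohol F15, which is isolated and purified.
  - n-BuLi (3.3 equiv, THF, −78 to −40 °C), then water, converts F15 into 23, where the route is rejoined.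

**Further compounds**
F1 | step 15 | (R)-1-[5-bromo-2,2-dimethyl-8-(triisopropylsilyloxy)-2H-chromen-6-yl]but-3-en-1-ol | O[C@@H](c1cc(O[Si](C(C)C)(C(C)C)C(C)C)c2c(c1Br)C=CC(C)(C)O2)CC=C
F2 | step 15 | (R)-1-Ar-but-3-en-1-ol | O[C@@H](c1cc(O[Si](C(C)C)(C(C)C)C(C)C)c2c(c1CC=C(C)C)C=CC(C)(C)O2)CC=C
F3 | step 15 | (R)-1-Ar-but-3-en-1-yl tert-butyldimethylsilyl ether | CC(C)(C)[Si](C)(C)O[C@@H](c1cc(O[Si](C(C)C)(C(C)C)C(C)C)c2c(c1CC=C(C)C)C=CC(C)(C)O2)CC=C
F4 | step 15 | (R)-5-Ar-5-(tert-butyldimethylsilyloxy)pentanal | CC(C)(C)[Si](C)(C)O[C@@H](c1cc(O[Si](C(C)C)(C(C)C)C(C)C)c2c(c1CC=C(C)C)C=CC(C)(C)O2)CCCC=O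
F5 | step 15 | (4E,10R)-10-Ar-10-(tert-butyldimethylsilyloxy)-3,3-dimethyldeca-1,4-dien-6-ol | CC(C)(C)[Si](C)(C)O[C@@H](c1cc(O[Si](C(C)C)(C(C)C)C(C)C)c2c(c1CC=C(C)C)C=CC(C)(C)O2)CCCC(O)/C=C/C(C)(C)C=C
F6 | step 15 | (4E,10R)-10-Ar-10-(tert-butyldimethylsilyloxy)-3,3-dimethyldeca-1,4-dien-6-one | CC(C)(C)[Si](C)(C)O[C@@H](c1cc(O[Si](C(C)C)(C(C)C)C(C)C)c2c(c1CC=C(C)C)C=CC(C)(C)O2)CCCC(=O)/C=C/C(C)(C)C=C
F7 | step 15 | (4E,10R)-10-Ar-10-(tert-butyldimethylsilyloxy)-7-diazo-3,3-dimethyldeca-1,4-dien-6-one | CC(C)(C)[Si](C)(C)O[C@@H](c1cc(O[Si](C(C)C)(C(C)C)C(C)C)c2c(c1CC=C(C)C)C=CC(C)(C)O2)CCC(=[N+]=[N-])C(=O)/C=C/C(C)(C)C=C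
F8 | step 15 | 4-[(3R)-3-Ar-3-(tert-butyldimethylsilyloxy)propyl]-2-(2-methylbut-3-en-2-yl)-5-(triisopropylsilyloxy)phenol | C=CC(C)(C)c1cc(CC[C@@H](O[Si](C)(C)C(C)(C)C)c2cc(O[Si](C(C)C)(C(C)C)C(C)C)c3c(c2CC=C(C)C)C=CC(C)(C)O3)c(O[Si](C(C)C)(C(C)C)C(C)C)cc1O
F9 | step 15 | 4-[(3R)-3-hydroxy-3-(8-hydroxy-2,2-dimethyl-5-prenyl-2H-chromen-6-yl)propyl]-6-(2-methylbut-3-en-2-yl)benzene-1,3-diol | C=CC(C)(C)c1cc(CC[C@@H](O)c2cc(O)c3c(c2CC=C(C)C)C=CC(C)(C)O3)c(O)cc1O
F10 | step 14 | (S)-5-Ar-5-[(E)-1,2-dichlorovinyloxy]pentanoic acid | Cl/C=C(/Cl)O[C@H](c1cc(O[Si](C(C)C)(C(C)C)C(C)C)c2c(c1CC=C(C)C)C=CC(C)(C)O2)CCCC(=O)O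
F11 | step 14 | (S)-5-Ar-5-[(E)-1,2-dichlorovinyloxy]-N-methoxy-N-methylpentanamide | Cl/C=C(/Cl)O[C@H](c1cc(O[Si](C(C)C)(C(C)C)C(C)C)c2c(c1CC=C(C)C)C=CC(C)(C)O2)CCCC(=O)N(C)OC
F12 | step 14 | (4E,10S)-10-Ar-3,3-dimethyl-10-[(trimethylsilyl)ethynyloxy]deca-1,4-dien-6-one | C[Si](C)(C)C#CO[C@H](c1cc(O[Si](C(C)C)(C(C)C)C(C)C)c2c(c1CC=C(C)C)C=CC(C)(C)O2)CCCC(=O)/C=C/C(C)(C)C=C
F13 | step 14 | (4E,10S)-10-Ar-7-diazo-3,3-dimethyl-10-[(trimethylsilyl)ethynyloxy]deca-1,4-dien-6-one | C[Si](C)(C)C#CO[C@H](c1cc(O[Si](C(C)C)(C(C)C)C(C)C)c2c(c1CC=C(C)C)C=CC(C)(C)O2)CCC(=[N+]=[N-])C(=O)/C=C/C(C)(C)C=C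
F14 | step 14 | (2S)-2-Ar-6-(2-methylbut-3-en-2-yl)-8-(trimethylsilyl)chroman-7-ol | C=CC(C)(C)c1cc2c(c([Si](C)(C)C)c1O)O[C@H](c1cc(O[Si](C(C)C)(C(C)C)C(C)C)c3c(c1CC=C(C)C)C=CC(C)(C)O3)CC2
F15 | step 12 | (4E,10S)-10-Ar-10-[(E)-1,2-dichlorovinyloxy]-3,3-dimethyldeca-1,4-dien-6-ol | Cl/C=C(/Cl)O[C@H](c1cc(O[Si](C(C)C)(C(C)C)C(C)C)c2c(c1CC=C(C)C)C=CC(C)(C)O2)CCCC(O)/C=C/C(C)(C)C=C
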